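**Plan**

1. The retrosynthesis cuts the two interflavan C4–C8 bonds (Friedel–Crafts), giving a gallocatechin C4 cation, a catechin C4 cation and a catechin nucleophile. Ring C of the catechin unit is then cut at C3–C4 (aldol bond) and at O1–C2 (oxa-Michael bond).
2. Enabling feature: in the lower catechin unit, C4 is a benzylic carbon on the phloroglucinol ring A, ortho to the ring oxygen O1. C3 lies between C4 and C2, which carries O1 and the catechol ring B. Ring A with O1–H and C4 as CHO is therefore a salicylaldehyde, and C2=C3 with a formyl helper on C3 is a cinnamaldehyde.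
3. Forward: amine-catalysed oxa-Michael addition (O1–C2) followed by aldol condensation (C3–C4) closes ring C. The formyl helper is then removed and C3–OH is introduced by hydroboration. The resulting benzylated catechin is used twice: as the lower unit and, after C4 oxidation, as the middle unit.
4. Chain assembly: the lower–middle bond is made first, then the gallocatechin unit (from (+)-gallocatechin) is attached to C8 of the middle unit. Deacetylation and hydrogenolysis finish the route.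
5. Stereochemistry: C2 of both catechin units comes from the organocatalyst, and C3 from hydroboration anti to the C2 aryl group. C2 and C3 of the top unit come from (+)-gallocatechin. Both C4 centres come from 3-O-acetyl participation (3,4-trans attack).

Key step: step 3

Remark: (+)-gallocatechin and both enantiomers of diphenylprolinol trimethylsilyl ether are taken as purchasable. Which catalyst enantiomer gives the 2R aldehyde is to be settled in a trial run.

**Route**

Step 1
Reactants: 1 2,4,6-trihydroxybenzaldehyde; 2 benzyl bromide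
Product: 3 4,6-bis(benzyloxy)-2-hydroxybenzaldehyde
Conditions: BnBr (2.1 equiv), K2CO3, DMF, 0 °C to rt
Reagents that add atoms: benzyl bromide, BrCc1ccccc1
Why: Williamson ether synthesis: the 4-hydroxyl (para to CHO, most acidic) and one of the two equivalent ortho hydroxyls are benzylated, while the last ortho hydroxyl is held in a hydrogen bond to the carbonyl oxygen and should survive a limited amount of benzyl bromide.

Step 2
Reactants: 4 3,4-bis(benzyloxy)benzaldehyde; 5 (triphenylphosphoranylidene)acetaldehyde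
Product: 6 (E)-3-[3,4-bis(benzyloxy)phenyl]prop-2-enal
Conditions: 5 (1.05 equiv), toluene, 80 °C
Reagents that add atoms: (triphenylphosphoranylidene)acetaldehyde, O=CC=P(c1ccccc1)(c1ccccc1)c1ccccc1
Why: Wittig reaction of the stabilised ylide with the aryl aldehyde should give the E-enal, and the near-stoichiometric amount of ylide limits further homologation of the product.

Step 3
Reactants: 3 4,6-bis(benzyloxy)-2-hydroxybenzaldehyde; 6 (E)-3-[3,4-bis(benzyloxy)phenyl]prop-2-enal
Product: 9 (2R)-5,7-bis(benzyloxy)-2-[3,4-bis(benzyloxy)phenyl]-2H-chromene-3-carbaldehyde, via oxa-Michael adduct 7 (not isolated), via aldol adduct 8 (not isolated)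
Conditions: 6 (1.2 equiv), diphenylprolinol trimethylsilyl ether (20 mol %, enantiomer as in the remark), 2-nitrobenzoic acid (20 mol %), 4 Å MS, toluene, rt, dark
Reagents that add atoms: none
Why: The secondary amine condenses with enal 6 to an E-iminium ion, the phenol oxygen of 3 adds to its β-carbon (future C2) on the face left open by the diphenyl(silyloxy)methyl group, and the resulting enamine carbon (future C3) attacks the neighbouring aryl aldehyde carbon (future C4), so that the pyran ring is closed by the C3–C4 bond; loss of water from aldol 8 and hydrolysis of the iminium ion release 9 and the catalyst. The closest known reaction type is the diarylprolinol silyl ether-catalysed domino oxa-Michael/aldol condensation of salicylaldehydes with cinnamaldehydes to 2-aryl-2H-chromene-3-carbaldehydes. Ring C closes by a 6-(enolexo)-exo-trig intramolecular aldol addition, and the following E1cB dehydration makes the otherwise reversible sequence irreversible. The only stereocentre that survives, C2, is set by the catalyst (in the oxa-Michael step or, under Curtin–Hammett conditions, in the catalyst-bound aldol step), while the transient C3 and C4 centres are erased by dehydration. The step needs 1,4-addition of the phenol instead of 1,2-addition, and closure onto the hindered, electron-rich 2,6-dioxygenated aldehyde; the ortho relation of OH and CHO on ring A secures both, because only this phenol can trap its own oxa-Michael adduct intramolecularly. The formyl group on C3 is the activating helper and is excised in step 4.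

Step 4
Reactants: 9 (2R)-5,7-bis(benzyloxy)-2-[3,4-bis(benzyloxy)phenyl]-2H-chromene-3-carbaldehyde
Product: 10 (2S)-5,7-bis(benzyloxy)-2-[3,4-bis(benzyloxy)phenyl]-2H-chromene
Conditions: RhCl(PPh3)3 (1.1 equiv), toluene, 90 °C, argon, dark
Reagents that add atoms: none
Why: Tsuji–Wilkinson decarbonylation: oxidative addition of the formyl C–H bond to RhCl(PPh3)3, extrusion of CO onto rhodium and C–H reductive elimination replace the helper CHO on C3 by H without moving the C3=C4 double bond or touching C2 (the descriptor changes from R to S only because the substituent ranking at C2 changes).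

Step 5
Reactants: 10 (2S)-5,7-bis(benzyloxy)-2-[3,4-bis(benzyloxy)phenyl]-2H-chromene; 11 hydrogen peroxide
Product: 13 5,7,3',4'-tetra-O-benzyl-(+)-catechin, via alkylborane 12 (not isolated)
Conditions: BH3·THF, THF, 0 °C to rt; then NaOH, H2O2, H2O, 0 °C to rt
Reagents that add atoms: hydrogen peroxide, OO
Why: Hydroboration–oxidation: borane adds syn to the styrene-type C3=C4 bond with boron on C3 (remote from ring A) and on the face opposite to the C2 aryl group, and oxidation with retention should give the 2,3-trans alcohol (2R,3S) and the C4 methylene.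

Step 6
Reactants: 13 5,7,3',4'-tetra-O-benzyl-(+)-catechin; 14 2-ethoxyethanol
Product: 15 (2R,3S,4S)-5,7-bis(benzyloxy)-2-[3,4-bis(benzyloxy)phenyl]-4-(2-ethoxyethoxy)chroman-3-ol
Conditions: DDQ (2 equiv), 2-ethoxyethanol (5 equiv), CH2Cl2, rt
Reagents that add atoms: 2-ethoxyethanol, CCOCCO
Why: Benzylic oxidation with DDQ: hydride abstraction from C4 gives a cation stabilised by the 5,7-dioxygenated ring A, which is trapped by the alcohol anti to the C2 aryl group; the C4 configuration is of no consequence because C4 is ionised again in step 8.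

Step 7
Reactants: 15 (2R,3S,4S)-5,7-bis(benzyloxy)-2-[3,4-bis(benzyloxy)phenyl]-4-(2-ethoxyethoxy)chroman-3-ol; 16 acetic anhydride
Product: 17 (2R,3S,4S)-5,7-bis(benzyloxy)-2-[3,4-bis(benzyloxy)phenyl]-4-(2-ethoxyethoxy)chroman-3-yl acetate
Conditions: Ac2O, pyridine, DMAP (cat.), rt
Reagents that add atoms: acetic anhydride, CC(=O)OC(C)=O
Why: DMAP-catalysed acylation of the secondary alcohol installs the 3-O-acetyl group that acts as the participating group in step 8.

Step 8
Reactants: 17 (2R,3S,4S)-5,7-bis(benzyloxy)-2-[3,4-bis(benzyloxy)phenyl]-4-(2-ethoxyethoxy)chroman-3-yl acetate; 13 5,7,3',4'-tetra-O-benzyl-(+)-catechin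
Product: 18 3-O-acetyl-5,7,3',4'-tetra-O-benzylcatechin-(4α→8)-5,7,3',4'-tetra-O-benzylcatechin
Conditions: 13 (4 equiv, excess recovered), TMSOTf (cat.), CH2Cl2, −78 °C
Reagents that add atoms: none
Why: Friedel–Crafts alkylation: TMSOTf ionises the C4 ether, the 3-acetoxy group bridges the cation on its own face, and C8 of 13 (the free position between O1 and the 7-benzyloxy group) attacks from the opposite face, which should give the 3,4-trans (4α→8) bond, while the excess of 13 suppresses chain growth.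

Step 9
Reactants: 19 (+)-gallocatechin; 2 benzyl bromide
Product: 20 5,7,3',4',5'-penta-O-benzyl-(+)-gallocatechin
Conditions: BnBr (5.5 equiv), K2CO3, DMF, 0 °C to rt, argon
Reagents that add atoms: benzyl bromide, BrCc1ccccc1
Why: Williamson ether synthesis of the five phenols, which are far more acidic than the secondary 3-hydroxyl; exclusion of oxygen protects the pyrogallol ring, and no stereocentre is touched.

Step 10
Reactants: 20 5,7,3',4',5'-penta-O-benzyl-(+)-gallocatechin; 14 2-ethoxyethanol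
Product: 21 (2R,3S,4S)-5,7-bis(benzyloxy)-4-(2-ethoxyethoxy)-2-[3,4,5-tris(benzyloxy)phenyl]chroman-3-ol
Conditions: DDQ (2 equiv), 2-ethoxyethanol (5 equiv), CH2Cl2, rt
Reagents that add atoms: 2-ethoxyethanol, CCOCCO
Why: Benzylic oxidation with DDQ as in step 6: the ring A-stabilised C4 cation is trapped by the alcohol, and the C4 configuration is lost again in step 12.

Step 11
Reactants: 21 (2R,3S,4S)-5,7-bis(benzyloxy)-4-(2-ethoxyethoxy)-2-[3,4,5-tris(benzyloxy)phenyl]chroman-3-ol; 16 acetic anhydride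
Product: 22 (2R,3S,4S)-5,7-bis(benzyloxy)-4-(2-ethoxyethoxy)-2-[3,4,5-tris(benzyloxy)phenyl]chroman-3-yl acetate
Conditions: Ac2O, pyridine, DMAP (cat.), rt
Reagents that add atoms: acetic anhydride, CC(=O)OC(C)=O
Why: DMAP-catalysed acylation of the secondary alcohol provides the participating 3-O-acetyl group for step 12.

Step 12
Reactants: 22 (2R,3S,4S)-5,7-bis(benzyloxy)-4-(2-ethoxyethoxy)-2-[3,4,5-tris(benzyloxy)phenyl]chroman-3-yl acetate; 18 3-O-acetyl-5,7,3',4'-tetra-O-benzylcatechin-(4α→8)-5,7,3',4'-tetra-O-benzylcatechin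
Product: 23 3-O-acetyl-5,7,3',4',5'-penta-O-benzylgallocatechin-(4α→8)-3-O-acetyl-5,7,3',4'-tetra-O-benzylcatechin-(4α→8)-5,7,3',4'-tetra-O-benzylcatechin
Conditions: 18 (2 equiv, excess recovered), TMSOTf (cat.), CH2Cl2, −78 °C
Reagents that add atoms: none
Why: Friedel–Crafts alkylation as in step 8: the acetoxy-bridged gallocatechin C4 cation should be attacked by C8 of the upper unit of 18 (the only free position of the dimer between a ring oxygen O1 and a benzyloxy group) from the face opposite to the 3-acetoxy group, which gives the second 4α→8 bond.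

Step 13
Reactants: 23 3-O-acetyl-5,7,3',4',5'-penta-O-benzylgallocatechin-(4α→8)-3-O-acetyl-5,7,3',4'-tetra-O-benzylcatechin-(4α→8)-5,7,3',4'-tetra-O-benzylcatechin
Product: 24 5,7,3',4',5'-penta-O-benzylgallocatechin-(4α→8)-5,7,3',4'-tetra-O-benzylcatechin-(4α→8)-5,7,3',4'-tetra-O-benzylcatechin
Conditions: n-Bu4NOH (aq.), THF, rt
Reagents that add atoms: none
Why: Saponification of the two hindered secondary acetates with a soluble hydroxide; benzyl ethers, interflavan bonds and all stereocentres are inert to these conditions.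

Step 14
Reactants: 24 5,7,3',4',5'-penta-O-benzylgallocatechin-(4α→8)-5,7,3',4'-tetra-O-benzylcatechin-(4α→8)-5,7,3',4'-tetra-O-benzylcatechin
Product: 25 gallocatechin-(4α→8)-catechin-(4α→8)-catechin (CNP0155646.1)
Conditions: H2 (1 atm), Pd(OH)2/C, THF/MeOH/H2O, rt; filtration, lyophilisation
Reagents that add atoms: none
Why: Hydrogenolysis of the thirteen benzyl ethers under neutral conditions should leave the C–C interflavan bonds, the ring C ethers and all eight stereocentres untouched.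

**Compound list**

1 | 2,4,6-trihydroxybenzaldehyde | O=Cc1c(O)cc(O)cc1O | starting material
2 | benzyl bromide | BrCc1ccccc1 | starting material
3 | 4,6-bis(benzyloxy)-2-hydroxybenzaldehyde | O=Cc1c(O)cc(OCc2ccccc2)cc1OCc1ccccc1 | intermediate
4 | 3,4-bis(benzyloxy)benzaldehyde | O=Cc1ccc(OCc2ccccc2)c(OCc2ccccc2)c1 | starting material
5 | (triphenylphosphoranylidene)acetaldehyde | O=CC=P(c1ccccc1)(c1ccccc1)c1ccccc1 | starting material
6 | (E)-3-[3,4-bis(benzyloxy)phenyl]prop-2-enal | O=C/C=C/c1ccc(OCc2ccccc2)c(OCc2ccccc2)c1 | intermediate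
7 | oxa-Michael adduct: (S)-4,6-bis(benzyloxy)-2-{1-[3,4-bis(benzyloxy)phenyl]-3-oxopropoxy}benzaldehyde (present as its enamine with the catalyst) | O=Cc1c(OCc2ccccc2)cc(OCc2ccccc2)cc1O[C@H](c1ccc(OCc2ccccc2)c(OCc2ccccc2)c1)CC=O | intermediate (not isolated)
8 | aldol adduct: (2S)-5,7-bis(benzyloxy)-2-[3,4-bis(benzyloxy)phenyl]-4-hydroxychromane-3-carbaldehyde (present as its iminium ion; C3 and C4 transient and undefined) | c1c(OCc3ccccc3)cc(OCc3ccccc3)c2c1O[C@H](c1ccc(OCc3ccccc3)c(OCc3ccccc3)c1)C(C=O)C2O | intermediate (not isolated)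
9 | (2R)-5,7-bis(benzyloxy)-2-[3,4-bis(benzyloxy)phenyl]-2H-chromene-3-carbaldehyde | c1c(OCc3ccccc3)cc(OCc3ccccc3)c2c1O[C@H](c1ccc(OCc3ccccc3)c(OCc3ccccc3)c1)C(C=O)=C2 | intermediate
10 | (2S)-5,7-bis(benzyloxy)-2-[3,4-bis(benzyloxy)phenyl]-2H-chromene | c1c(OCc3ccccc3)cc(OCc3ccccc3)c2c1O[C@H](c1ccc(OCc3ccccc3)c(OCc3ccccc3)c1)C=C2 | intermediate
11 | hydrogen peroxide | OO | starting material
12 | alkylborane: [(2S,3S)-5,7-bis(benzyloxy)-2-[3,4-bis(benzyloxy)phenyl]chroman-3-yl]borane (2,3-trans) | c1c(OCc3ccccc3)cc(OCc3ccccc3)c2c1O[C@H](c1ccc(OCc3ccccc3)c(OCc3ccccc3)c1)[C@@H](B)C2 | intermediate (not isolated)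
13 | 5,7,3',4'-tetra-O-benzyl-(+)-catechin = (2R,3S)-5,7-bis(benzyloxy)-2-[3,4-bis(benzyloxy)phenyl]chroman-3-ol | c1c(OCc3ccccc3)cc(OCc3ccccc3)c2c1O[C@H](c1ccc(OCc3ccccc3)c(OCc3ccccc3)c1)[C@@H](O)C2 | intermediate
14 | 2-ethoxyethanol | CCOCCO | starting material
15 | (2R,3S,4S)-5,7-bis(benzyloxy)-2-[3,4-bis(benzyloxy)phenyl]-4-(2-ethoxyethoxy)chroman-3-ol | c1c(OCc3ccccc3)cc(OCc3ccccc3)c2c1O[C@H](c1ccc(OCc3ccccc3)c(OCc3ccccc3)c1)[C@@H](O)[C@H]2OCCOCC | intermediate
16 | acetic anhydride | CC(=O)OC(C)=O | starting material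
17 | (2R,3S,4S)-5,7-bis(benzyloxy)-2-[3,4-bis(benzyloxy)phenyl]-4-(2-ethoxyethoxy)chroman-3-yl acetate | c1c(OCc3ccccc3)cc(OCc3ccccc3)c2c1O[C@H](c1ccc(OCc3ccccc3)c(OCc3ccccc3)c1)[C@@H](OC(C)=O)[C@H]2OCCOCC | intermediate
18 | 3-O-acetyl-5,7,3',4'-tetra-O-benzylcatechin-(4α→8)-5,7,3',4'-tetra-O-benzylcatechin (upper unit 2R,3S,4S; lower unit 2R,3S) | c1c(OCc3ccccc3)cc(OCc3ccccc3)c2c1O[C@H](c1ccc(OCc3ccccc3)c(OCc3ccccc3)c1)[C@@H](OC(C)=O)[C@@H]2c1c(OCc3ccccc3)cc(OCc3ccccc3)c2c1O[C@H](c1ccc(OCc3ccccc3)c(OCc3ccccc3)c1)[C@@H](O)C2 | intermediate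
19 | (+)-gallocatechin (2R,3S) | Oc1cc(O)c2c(c1)O[C@H](c1cc(O)c(O)c(O)c1)[C@@H](O)C2 | starting material
20 | 5,7,3',4',5'-penta-O-benzyl-(+)-gallocatechin | C(c3ccccc3)Oc1cc(OCc3ccccc3)c2c(c1)O[C@H](c1cc(OCc3ccccc3)c(OCc3ccccc3)c(OCc3ccccc3)c1)[C@@H](O)C2 | intermediate
21 | (2R,3S,4S)-5,7-bis(benzyloxy)-4-(2-ethoxyethoxy)-2-[3,4,5-tris(benzyloxy)phenyl]chroman-3-ol | C(c3ccccc3)Oc1cc(OCc3ccccc3)c2c(c1)O[C@H](c1cc(OCc3ccccc3)c(OCc3ccccc3)c(OCc3ccccc3)c1)[C@@H](O)[C@H]2OCCOCC | intermediate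
22 | (2R,3S,4S)-5,7-bis(benzyloxy)-4-(2-ethoxyethoxy)-2-[3,4,5-tris(benzyloxy)phenyl]chroman-3-yl acetate | C(c3ccccc3)Oc1cc(OCc3ccccc3)c2c(c1)O[C@H](c1cc(OCc3ccccc3)c(OCc3ccccc3)c(OCc3ccccc3)c1)[C@@H](OC(C)=O)[C@H]2OCCOCC | intermediate
23 | 3-O-acetyl-5,7,3',4',5'-penta-O-benzylgallocatechin-(4α→8)-3-O-acetyl-5,7,3',4'-tetra-O-benzylcatechin-(4α→8)-5,7,3',4'-tetra-O-benzylcatechin | C(c3ccccc3)Oc1cc(OCc3ccccc3)c2c(c1)O[C@H](c1cc(OCc3ccccc3)c(OCc3ccccc3)c(OCc3ccccc3)c1)[C@@H](OC(C)=O)[C@@H]2c1c(OCc3ccccc3)cc(OCc3ccccc3)c2c1O[C@H](c1ccc(OCc3ccccc3)c(OCc3ccccc3)c1)[C@@H](OC(C)=O)[C@@H]2c1c(OCc3ccccc3)cc(OCc3ccccc3)c2c1O[C@H](c1ccc(OCc3ccccc3)c(OCc3ccccc3)c1)[C@@H](O)C2 | intermediate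
24 | 5,7,3',4',5'-penta-O-benzylgallocatechin-(4α→8)-5,7,3',4'-tetra-O-benzylcatechin-(4α→8)-5,7,3',4'-tetra-O-benzylcatechin | C(c3ccccc3)Oc1cc(OCc3ccccc3)c2c(c1)O[C@H](c1cc(OCc3ccccc3)c(OCc3ccccc3)c(OCc3ccccc3)c1)[C@@H](O)[C@@H]2c1c(OCc3ccccc3)cc(OCc3ccccc3)c2c1O[C@H](c1ccc(OCc3ccccc3)c(OCc3ccccc3)c1)[C@@H](O)[C@@H]2c1c(OCc3ccccc3)cc(OCc3ccccc3)c2c1O[C@H](c1ccc(OCc3ccccc3)c(OCc3ccccc3)c1)[C@@H](O)C2 | intermediate
25 | gallocatechin-(4α→8)-catechin-(4α→8)-catechin, CNP0155646.1 (all units 2R,3S; top unit 4S, middle unit 4R) | Oc1cc(O)c2c(c1)O[C@H](c1cc(O)c(O)c(O)c1)[C@@H](O)[C@@H]2c1c(O)cc(O)c2c1O[C@H](c1ccc(O)c(O)c1)[C@@H](O)[C@@H]2c1c(O)cc(O)c2c1O[C@H](c1ccc(O)c(O)c1)[C@@H](O)C2 | target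

**Summary**

Total step count: 14.
Longest linear sequence: 10 steps (steps 1, 3, 4, 5, 6, 7, 8, 12, 13, 14, counted from 1).

**Steps most likely to fail**

Step 3. The aldol closure onto the hindered, electron-rich ring A aldehyde may be slow. The reversible oxa-Michael addition is then either not trapped (low conversion) or trapped with poor facial selectivity (low enantiomeric purity at C2). The fallback sets out from 3 and 6 and comes back to the route at 10, so that step 4 is bypassed as well. Aldehyde 3 is methylenated (Ph3PCH3Br, KOtBu, THF) to 3,5-bis(benzyloxy)-2-ethenylphenol F1. Enal 6 is reduced (NaBH4, CeCl3·7H2O, MeOH) to (E)-3-[3,4-bis(benzyloxy)phenyl]prop-2-en-1-ol F2, which is converted (ClCO2Me, pyridine) into (E)-3-[3,4-bis(benzyloxy)phenyl]prop-2-en-1-yl methyl carbonate F3. The sodium salt of F1 (NaH) and F3 are joined by an enantioselective, branched-selective allylic etherification ([Ir(cod)Cl]2, binaphthol-derived phosphoramidite ligand, THF) to 1,5-bis(benzyloxy)-3-{[(1S)-1-[3,4-bis(benzyloxy)phenyl]prop-2-en-1-yl]oxy}-2-ethenylbenzene F4. Ring-closing metathesis of F4 (second-generation Grubbs catalyst, (H2IMes)(PCy3)Cl2Ru=CHPh, CH2Cl2, 40 °C) then closes the same C3–C4 bond as the C3=C4 double bond and gives 10.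

Step 4. Decarbonylation of the electron-rich conjugated aldehyde may stay incomplete at a temperature low enough to keep C2 intact. Alternatively, configuration at C2 may be lost by thermal electrocyclic ring opening or by metal-assisted ionisation of the allylic C2–O1 bond. The fallback sets out from 9 and comes back at 13, so that step 5 is bypassed; the formyl carbon is then exchanged for the C3 oxygen instead of being removed. Conjugate reduction of 9 (Hantzsch ester, dibenzylammonium trifluoroacetate, THF) should give (2S,3S)-5,7-bis(benzyloxy)-2-[3,4-bis(benzyloxy)phenyl]chromane-3-carbaldehyde F5, because the C3 centre equilibrates under the amine salt to the 2,3-trans isomer. Baeyer–Villiger oxidation (mCPBA, NaHCO3, CH2Cl2, 0 °C) inserts oxygen with retention at C3 and gives 5,7,3',4'-tetra-O-benzyl-(+)-catechin 3-O-formate F6. Methanolysis (K2CO3, MeOH) of F6 gives 13.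

Step 12. The cation may attack C6 of either unit of the dimer instead of C8 of its upper unit, and the electrophile may condense with itself and grow chains. The fallback sets out from 22 and 13 and comes back at 23; it reverses the order of chain assembly so that the nucleophile is always the monomer in excess. Condensation of 22 with an excess of 13 (TMSOTf, CH2Cl2, −78 °C) gives 3-O-acetyl-5,7,3',4',5'-penta-O-benzylgallocatechin-(4α→8)-5,7,3',4'-tetra-O-benzylcatechin F7. Oxidation of the only remaining benzylic CH2 (DDQ, 2-ethoxyethanol, CH2Cl2) gives its 4-(2-ethoxyethoxy) derivative on the lower unit F8, and acetylation (Ac2O, pyridine, DMAP) gives the diacetate F9. Condensation of F9 with an excess of 13 (TMSOTf, CH2Cl2, −78 °C) then gives 23.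

**Further compounds**

F1 | step 3 | 3,5-bis(benzyloxy)-2-ethenylphenol | C=Cc1c(O)cc(OCc2ccccc2)cc1OCc1ccccc1
F2 | step 3 | (E)-3-[3,4-bis(benzyloxy)phenyl]prop-2-en-1-ol | OC/C=C/c1ccc(OCc2ccccc2)c(OCc2ccccc2)c1
F3 | step 3 | (E)-3-[3,4-bis(benzyloxy)phenyl]prop-2-en-1-yl methyl carbonate | COC(=O)OC/C=C/c1ccc(OCc2ccccc2)c(OCc2ccccc2)c1
F4 | step 3 | 1,5-bis(benzyloxy)-3-{[(1S)-1-[3,4-bis(benzyloxy)phenyl]prop-2-en-1-yl]oxy}-2-ethenylbenzene | C=Cc1c(OCc2ccccc2)cc(OCc2ccccc2)cc1O[C@H](c1ccc(OCc2ccccc2)c(OCc2ccccc2)c1)C=C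
F5 | step 4 | (2S,3S)-5,7-bis(benzyloxy)-2-[3,4-bis(benzyloxy)phenyl]chromane-3-carbaldehyde (2,3-trans) | c1c(OCc3ccccc3)cc(OCc3ccccc3)c2c1O[C@H](c1ccc(OCc3ccccc3)c(OCc3ccccc3)c1)[C@@H](C=O)C2
F6 | step 4 | 5,7,3',4'-tetra-O-benzyl-(+)-catechin 3-O-formate | c1c(OCc3ccccc3)cc(OCc3ccccc3)c2c1O[C@H](c1ccc(OCc3ccccc3)c(OCc3ccccc3)c1)[C@@H](OC=O)C2
F7 | step 12 | 3-O-acetyl-5,7,3',4',5'-penta-O-benzylgallocatechin-(4α→8)-5,7,3',4'-tetra-O-benzylcatechin | C(c3ccccc3)Oc1cc(OCc3ccccc3)c2c(c1)O[C@H](c1cc(OCc3ccccc3)c(OCc3ccccc3)c(OCc3ccccc3)c1)[C@@H](OC(C)=O)[C@@H]2c1c(OCc3ccccc3)cc(OCc3ccccc3)c2c1O[C@H](c1ccc(OCc3ccccc3)c(OCc3ccccc3)c1)[C@@H](O)C2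
F8 | step 12 | 3-O-acetyl-5,7,3',4',5'-penta-O-benzylgallocatechin-(4α→8)-5,7,3',4'-tetra-O-benzyl-4-(2-ethoxyethoxy)catechin (lower unit 4S) | C(c3ccccc3)Oc1cc(OCc3ccccc3)c2c(c1)O[C@H](c1cc(OCc3ccccc3)c(OCc3ccccc3)c(OCc3ccccc3)c1)[C@@H](OC(C)=O)[C@@H]2c1c(OCc3ccccc3)cc(OCc3ccccc3)c2c1O[C@H](c1ccc(OCc3ccccc3)c(OCc3ccccc3)c1)[C@@H](O)[C@H]2OCCOCC
F9 | step 12 | 3-O-acetyl-5,7,3',4',5'-penta-O-benzylgallocatechin-(4α→8)-3-O-acetyl-5,7,3',4'-tetra-O-benzyl-4-(2-ethoxyethoxy)catechin (lower unit 4S) | C(c3ccccc3)Oc1cc(OCc3ccccc3)c2c(c1)O[C@H](c1cc(OCc3ccccc3)c(OCc3ccccc3)c(OCc3ccccc3)c1)[C@@H](OC(C)=O)[C@@H]2c1c(OCc3ccccc3)cc(OCc3ccccc3)c2c1O[C@H](c1ccc(OCc3ccccc3)c(OCc3ccccc3)c1)[C@@H](OC(C)=O)[C@H]2OCCOCC
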